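## Analysis of the target

- The target 24 is a 2H-chromene: benzene ring A is fused to pyran ring B (O1, C2, C3=C4, C4a, C8a). Ring A carries an acetyl group at C6 and a hydroxyl at C7. C2 carries a methyl group and a CH2O ester of (E)-ferulic acid.
- C2 is the only stereocentre. It is R, fully substituted (O1, C3, CH3, CH2O), and has no second centre that could relay or correct it.
- The sensitive groups are the tertiary allylic ether C2–O1 and the styrene-type C3=C4 bond (acid, electrophiles), the ortho-hydroxy aryl ketone, two phenols, and the cinnamate ester (Michael acceptor, cleaved by base and nucleophiles).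
- The difficulty is that the two carbon substituents at C2, CH3 and CH2OR, differ by one oxygen only. Closing ring B by adding O1 to C2 would have to tell them apart in a step that is usually reversible.
- The plan rests on the bond between C2 and the ring oxygen O1. If C4 is taken out of ring B, C2 becomes the α-carbon of a benzofuran-3(2H)-one, flanked by O1 and the C3 carbonyl. That carbon is acidic and gives a flat enol derivative, to which a one-carbon electrophile can be added under catalyst control.
- C2 is therefore built on the five-membered ketone, C4 is inserted between C3 and C4a afterwards, and the C3 carbonyl left by the insertion is used to make C3=C4.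

## Retrosynthetic reasoning

**24 ⇒ 23 ⇒ 19 + 21 (via 22).** The ester C–O bond between the C2 hydroxymethyl oxygen and the cinnamoyl carbon is cut first. The feruloyl unit has an electron-rich styrene, a Michael acceptor and a free phenol, none of which would survive a diazo reagent, an organolithium or a boron Lewis acid, so it is attached last. The acid partner is 21, the aryl acetate of 20, activated as 22. The forward step has to acylate a neopentyl-type primary alcohol beside the C7 phenol, and the last step has to remove only the aryl acetate.

**19 ⇒ 18 ⇒ 17.** The silyl group on the primary oxygen and the methyl group on O7 are removed next. The methyl ether sits ortho to the acetyl group, so a boron Lewis acid can chelate between the two oxygens and cleave this ether under mild conditions. Removing the methyl group before the silyl group keeps the primary alcohol masked while the Lewis acid is present.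

**17 ⇒ 15 (via 16).** The C6–acetyl bond is cut so that the ring expansion meets one ketone only. A Lewis-acid acetylation would have the right regiochemistry. However, every intermediate of this stage carries a silyl ether together with either a free C3 hydroxyl or the C3=C4 styrene, and none of these tolerates an acylium ion with a strong Lewis acid. C6 is therefore first marked with bromine under neutral conditions (13 from 12), using the same directing effects (para to O1, ortho to the methoxy group). The acetyl group enters later through the aryllithium 16.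

**15 ⇒ 14 ⇒ 13 ⇒ 12 ⇒ 11.** The C3=C4 double bond is traced back to the C3 ketone by reduction, sulfonylation and base-induced elimination. C2 has no hydrogen, so elimination can only go towards the benzylic C4. The C3 epimers of 12 to 14 need not be separated.

**11 ⇒ 8 + 9 (via 10).** This is the key disconnection. C4 is removed, which cuts C3–C4 and C4–C4a and contracts ring B to the benzofuran-3(2H)-one 8. Forward, the diazo carbon of 9 adds to the C3 carbonyl and the aryl carbon shifts onto it. The gain is that the hard stereocentre now sits on a five-membered ketone, where it is easy to make. The forward step needs the aryl carbon to migrate in preference to C2, and the insertion to stop after one carbon.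

**8 ⇒ 7 ⇒ 5 + 6.** The C2–CH2O bond is cut. Forward, the flat enol silane 5 adds to 6 under a chiral scandium catalyst, which sets C2. Silylation to 8 follows at once, because the free β-hydroxy ketone 7 could lose 6 again, and with it the stereocentre.

**5 ⇒ 4 ⇒ 3 ⇒ 1 + 2.** The benzofuranone comes from O1–C2 ether formation within 3 and from acylation of 1 with 2 (the C3–C3a bond). The symmetric diether 1 has only one kind of reactive position, so no regioisomer can form. The Lewis acid then removes the methyl group next to the new ketone.

## Alternatives that were turned down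

**Alternative 1:** Cutting O1–C2 and C2–C3 leads back to 4,6-diacetylresorcinol A1 and 1-{[tert-butyl(dimethyl)silyl]oxy}propan-2-one A2.
- **Forward step:** a chiral primary amine–thiourea with an acid cocatalyst would condense one acetyl group of A1 with the carbonyl of A2 (C2–C3). The neighbouring phenol would then add to the β-carbon of the enone (O1–C2), giving the chroman-4-one A3.
- **For:** A1 is symmetric, so whichever acetyl reacts, the other ends at C6 beside the C7 hydroxyl. Ring A is complete and unprotected after one step, and A3 would be about four steps from 24.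
- **Against:** C2 would be made by adding oxygen to a β,β-disubstituted enone whose β-groups (CH3, CH2OSi) are nearly the same size. The addition is reversible, so both the level of induction and its persistence are doubtful. A2 can enolise to either side and self-condense, and both acetyl groups of A1 can react. A3 also holds two aryl ketones conjugated to ring oxygens, and the reduction at C4 would have to choose between them.
- **Comparison:** this route is clearly stronger on step count. The chosen route pays for its length with a stereocentre made by irreversible C–C bond formation on a flat enol derivative, and it never has two ketones in one intermediate.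

**Alternative 2:** Cutting C4–C4a and C8a–O1 leads to 1-[5-bromo-4-fluoro-2-(methoxymethoxy)phenyl]ethan-1-one A4 and the cyclic Z-alkenylboron compound (5R)-5-({[tert-butyl(dimethyl)silyl]oxy}methyl)-5-methyl-1,2-oxaborol-2(5H)-ol A5.
- **Forward step:** Suzuki–Miyaura coupling at the C–B bond of A5 would form C4–C4a and free the tertiary alkoxide. The alkoxide displaces the fluoride para to the acetyl group and closes ring B, giving the protected chromene A6 in one flask.
- **For:** the stereocentre arrives with A5 and no later step touches it. The ring of A5 fixes the Z geometry that the cyclisation needs, the substitution is intramolecular and activated, and the acetyl group and the alkene are in place at once.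
- **Against:** telling CH3 from CH2OSi at a tertiary carbinol is only moved into the synthesis of A5, which takes several steps. A4 needs a regiocontrolled halogenation pattern. The coupling must outrun protodeboronation of a hindered alkenylboron unit under base beside an enolisable ketone. The acetal on O7 must come off with acid from an acid-sensitive chromene.
- **Comparison:** this alternative is stronger in convergence and in the security of C2, and it reaches the chromene directly. The chosen route offers instead a stereocentre made catalytically in the main line from bulk aromatics, and a key step whose two possible migration outcomes both lead on.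

**Alternative 3:** Cutting O1–C2 and C3–C4 leads to 5-acetyl-2,4-dihydroxybenzaldehyde A7 and (E)-4-{[tert-butyl(dimethyl)silyl]oxy}-3-methylbut-2-enal A8.
- **Forward step:** a diarylprolinol silyl ether with an acid cocatalyst would turn A8 into its iminium ion. The hydroxyl ortho to the formyl group of A7 would add to the β-carbon (O1–C2), and the resulting enamine would condense with the formyl group (C3–C4), giving the 3-formylchromene A9.
- **For:** one step takes two small pieces to the bicyclic core with ring A complete, using a reaction type well tried for β-monosubstituted enals.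
- **Against:** A8 is β,β-disubstituted, so the iminium ion is hindered and the oxygen addition that makes the quaternary centre is slow and reversible. The sense of induction depends on an alkene geometry that can scramble through the dienamine, and the dienamine can also expel the silyloxy group. A7 offers a second phenol and an acetyl group to the catalyst. The formyl group at C3 of A9 is one carbon too many and would have to be removed by decarbonylation on a sensitive chromene.
- **Comparison:** it would be shorter than the chosen route if it worked. The chosen route carries no carbon that must be taken out again, and it fixes C2 by a C–C bond that cannot reopen.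

Key step: step 6

Assumption: which enantiomer of the bipyridine diol ligand in step 4 gives (S)-7 must be found by a trial with each antipode; the route is written for the one that sends formaldehyde to the Si face of C2 of 5.

## Route

Step 1
Reactants: 1 1,3-dimethoxybenzene; 2 2-chloropropanoyl chloride (racemic)
Product: 3 2-chloro-1-(2-hydroxy-4-methoxyphenyl)propan-1-one (racemic)
Conditions: AlCl3 (2.5 equiv), CH2Cl2, 0 °C → 40 °C; aq. HCl work-up
Reagents that add atoms: none
Why: Friedel–Crafts acylation at C4 of 1, the only unhindered activated position type, followed in the same flask by AlCl3 cleavage of the methoxy group ortho to the new ketone through its six-membered chelate; the other methoxy group cannot chelate and should stay.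

Step 2
Reactants: 3 2-chloro-1-(2-hydroxy-4-methoxyphenyl)propan-1-one
Product: 4 6-methoxy-2-methyl-1-benzofuran-3(2H)-one (racemic)
Conditions: NaOAc, EtOH, reflux, N2
Reagents that add atoms: none
Why: intramolecular Williamson ether formation (5-exo-tet) of the phenoxide on the α-chloro ketone, the standard closure of benzofuran-3(2H)-ones.

Step 3
Reactants: 4 6-methoxy-2-methyl-1-benzofuran-3(2H)-one
Product: 5 [(6-methoxy-2-methyl-1-benzofuran-3-yl)oxy]trimethylsilane
Conditions: TMSOTf, Et3N, CH2Cl2, 0 °C
Reagents that add atoms: trimethylsilyl trifluoromethanesulfonate, C[Si](C)(C)OS(=O)(=O)C(F)(F)F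
Why: soft enolisation and O-silylation of an acidic ketone whose enol is an aromatic benzofuran; the stereocentre of racemic 4 is erased, so all of 4 is usable.

Step 4
Reactants: 5 [(6-methoxy-2-methyl-1-benzofuran-3-yl)oxy]trimethylsilane; 6 formaldehyde (aqueous solution)
Product: 7 (2S)-2-(hydroxymethyl)-6-methoxy-2-methyl-1-benzofuran-3(2H)-one
Conditions: Sc(OTf)3 (10 mol%), enantiopure 6,6'-bis(1-hydroxy-2,2-dimethylpropyl)-2,2'-bipyridine (12 mol%), DME–H2O, −20 °C
Reagents that add atoms: none
Why: Mukaiyama-type aldol addition (hydroxymethylation) of a fully substituted enol silane to formaldehyde in aqueous medium, established with this catalyst type for enol silanes of α-methyl benzo-fused cyclic ketones; the chiral scandium complex holds formaldehyde and leaves one approach to the flat enol silane open, so that the C2 Si face should react and C2 becomes S.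

Step 5
Reactants: 7 (2S)-2-(hydroxymethyl)-6-methoxy-2-methyl-1-benzofuran-3(2H)-one
Product: 8 (2S)-2-({[tert-butyl(dimethyl)silyl]oxy}methyl)-6-methoxy-2-methyl-1-benzofuran-3(2H)-one
Conditions: TBSCl, imidazole, DMF, 0 °C → rt
Reagents that add atoms: tert-butyldimethylsilyl chloride, CC(C)(C)[Si](C)(C)Cl
Why: silyl ether formation with a weak base only, so that no alkoxide forms that could open the retro-aldol path and lose the stereocentre; the C2 centre is not touched.

Step 6
Reactants: 8 (2S)-2-({[tert-butyl(dimethyl)silyl]oxy}methyl)-6-methoxy-2-methyl-1-benzofuran-3(2H)-one; 9 (trimethylsilyl)diazomethane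
Product: 11 (2S)-2-({[tert-butyl(dimethyl)silyl]oxy}methyl)-7-methoxy-2-methyl-2H-chromen-3(4H)-one, via C4-silyl chroman-3-one 10 (not isolated)
Conditions: Sc(OTf)3 (20 mol%), 9 (2 equiv), CH2Cl2, −78 → 0 °C; then 1 M HCl, THF, 0 °C, brief
Reagents that add atoms: none
Why: Proposed new method: trivalent scandium activates the C3 carbonyl of 8, the diazo carbon of 9 adds to it, and loss of N2 from the β-oxido diazonium is coupled to a 1,2-shift of the aryl carbon C3a onto the former diazo carbon, which makes C3–C4 and C4–C4a in one event. The closest known reaction type is the Lewis-acid-promoted diazoalkane homologation of benzo-fused cyclic ketones (1-indanones to 2-tetralones, 1-tetralones to 2-benzosuberones); it has not been shown on 2,2-disubstituted benzofuran-3(2H)-ones. Ring B is not closed by a cyclisation: the five-membered ring grows to the six-membered ring by insertion of one carbon through the 1,2-shift. No stereocentre of the product is made here; C2 is quaternary, cannot enolise and is a spectator, and the silyl-bearing C4 centre of 10 is erased on protodesilylation to 11. The selectivity needed is migration of the aryl carbon and not of C2; the aryl group is para-methoxy- and ortho-alkoxy-substituted and bridges well, whereas C2 is a crowded quaternary carbon that would have to move next to the bulky silyl group of the reagent. If C2 migrated instead, the chroman-4-one would form, and reduction and elimination would lead from it to the same C3=C4 alkene. A second insertion is held back because the first product is the hindered α-silyl ketone 10 (or its enol silane), which is set free only in the acidic work-up, and 8 has no other carbonyl group.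

Step 7
Reactants: 11 (2S)-2-({[tert-butyl(dimethyl)silyl]oxy}methyl)-7-methoxy-2-methyl-2H-chromen-3(4H)-one
Product: 12 (2S)-2-({[tert-butyl(dimethyl)silyl]oxy}methyl)-7-methoxy-2-methyl-3,4-dihydro-2H-chromen-3-ol (mixture of C3 epimers)
Conditions: NaBH4, MeOH–THF, 0 °C
Reagents that add atoms: none
Why: hydride reduction of a saturated ketone; the new C3 centre forms as a mixture, which does not matter because C3 becomes sp2 again in step 9.

Step 8
Reactants: 12 (2S)-2-({[tert-butyl(dimethyl)silyl]oxy}methyl)-7-methoxy-2-methyl-3,4-dihydro-2H-chromen-3-ol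
Product: 13 (2S)-6-bromo-2-({[tert-butyl(dimethyl)silyl]oxy}methyl)-7-methoxy-2-methyl-3,4-dihydro-2H-chromen-3-ol (mixture of C3 epimers)
Conditions: NBS (1.05 equiv), MeCN, 0 °C, dark
Reagents that add atoms: N-bromosuccinimide, BrN1C(=O)CCC1=O
Why: electrophilic aromatic bromination of a resorcinol-diether-type ring; C6 is para to O1 and ortho to the methoxy group, while C8 lies between two oxygens and is hindered; the neutral conditions leave the silyl ether and the alcohol alone.

Step 9
Reactants: 13 (2S)-6-bromo-2-({[tert-butyl(dimethyl)silyl]oxy}methyl)-7-methoxy-2-methyl-3,4-dihydro-2H-chromen-3-ol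
Product: 15 {[(2R)-6-bromo-7-methoxy-2-methyl-2H-chromen-2-yl]methoxy}(tert-butyl)dimethylsilane, via C3 mesylate 14 (not isolated)
Conditions: MsCl, Et3N, CH2Cl2, 0 °C; then DBU, toluene, 100 °C
Reagents that add atoms: none
Why: sulfonate formation and base-induced E2 elimination; C2 has no hydrogen, so only a benzylic C4–H can be lost and the alkene can form only as C3=C4; the C2 descriptor changes from S to R only because C3 now ranks below CH2O.

Step 10
Reactants: 15 {[(2R)-6-bromo-7-methoxy-2-methyl-2H-chromen-2-yl]methoxy}(tert-butyl)dimethylsilane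
Product: 17 1-[(2R)-2-({[tert-butyl(dimethyl)silyl]oxy}methyl)-7-methoxy-2-methyl-2H-chromen-6-yl]ethan-1-one, via C6 aryllithium 16 (not isolated)
Conditions: n-BuLi (1.1 equiv), THF, −78 °C; then MeC(O)N(OMe)Me, −78 → 0 °C; aq. NH4Cl
Reagents that add atoms: N-methoxy-N-methylacetamide, CC(=O)N(C)OC
Why: bromine–lithium exchange is much faster than any addition to the chromene at −78 °C, and acylation with a Weinreb amide stops at the chelated tetrahedral adduct, so the methyl ketone appears only on quench.

Step 11
Reactants: 17 1-[(2R)-2-({[tert-butyl(dimethyl)silyl]oxy}methyl)-7-methoxy-2-methyl-2H-chromen-6-yl]ethan-1-one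
Product: 18 1-[(2R)-2-({[tert-butyl(dimethyl)silyl]oxy}methyl)-7-hydroxy-2-methyl-2H-chromen-6-yl]ethan-1-one
Conditions: BCl3 (1.5 equiv), CH2Cl2, −78 → −30 °C; aq. NaHCO3
Reagents that add atoms: none
Why: chelation-directed cleavage of an aryl methyl ether ortho to a ketone; boron bridges the acetyl and methoxy oxygens and chloride takes the methyl group at low temperature; any silyl ether lost here converges with the product of step 12.

Step 12
Reactants: 18 1-[(2R)-2-({[tert-butyl(dimethyl)silyl]oxy}methyl)-7-hydroxy-2-methyl-2H-chromen-6-yl]ethan-1-one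
Product: 19 1-[(2R)-7-hydroxy-2-(hydroxymethyl)-2-methyl-2H-chromen-6-yl]ethan-1-one
Conditions: HF·pyridine, THF–pyridine, 0 °C → rt
Reagents that add atoms: none
Why: fluoride-driven cleavage of the primary silyl ether; the pyridine buffer keeps the medium mild enough for the allylic ether C2–O1 and the alkene.

Step 13
Reactants: 20 ferulic acid, (E)-3-(4-hydroxy-3-methoxyphenyl)prop-2-enoic acid
Product: 21 (E)-3-[4-(acetyloxy)-3-methoxyphenyl]prop-2-enoic acid
Conditions: Ac2O, pyridine, rt; then H2O
Reagents that add atoms: acetic anhydride, CC(=O)OC(C)=O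
Why: acetylation of the phenol; the mixed anhydride formed at the carboxyl group is hydrolysed in the aqueous work-up, so that only the aryl acetate remains.

Step 14
Reactants: 19 1-[(2R)-7-hydroxy-2-(hydroxymethyl)-2-methyl-2H-chromen-6-yl]ethan-1-one; 21 (E)-3-[4-(acetyloxy)-3-methoxyphenyl]prop-2-enoic acid
Product: 23 [(2R)-6-acetyl-7-hydroxy-2-methyl-2H-chromen-2-yl]methyl (E)-3-[4-(acetyloxy)-3-methoxyphenyl]prop-2-enoate, via acid chloride 22 (not isolated)
Conditions: 21, (COCl)2, cat. DMF, CH2Cl2, 0 °C → rt, evaporate; then 19, pyridine, cat. DMAP, CH2Cl2, 0 °C → rt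
Reagents that add atoms: none
Why: acid chloride formation and acylation of the primary alcohol; the C7 phenol is tied up in a hydrogen bond to the ortho acetyl group and is a poor nucleophile, and any aryl ester formed there would be cleaved in step 15.

Step 15
Reactants: 23 [(2R)-6-acetyl-7-hydroxy-2-methyl-2H-chromen-2-yl]methyl (E)-3-[4-(acetyloxy)-3-methoxyphenyl]prop-2-enoate
Product: 24 [(2R)-6-acetyl-7-hydroxy-2-methyl-2H-chromen-2-yl]methyl (E)-3-(4-hydroxy-3-methoxyphenyl)prop-2-enoate
Conditions: pyrrolidine (3 equiv), CH2Cl2, 0 °C
Reagents that add atoms: none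
Why: aminolysis of an aryl acetate, which is far faster than aminolysis of the hindered alkyl cinnamate; the ketone, the alkenes and C2 are not affected.

## Compound list

1 | 1,3-dimethoxybenzene | COc1cccc(OC)c1 | starting material
2 | 2-chloropropanoyl chloride (racemic) | CC(Cl)C(Cl)=O | starting material
3 | 2-chloro-1-(2-hydroxy-4-methoxyphenyl)propan-1-one (racemic) | CC(Cl)C(=O)c1ccc(OC)cc1O | intermediate
4 | 6-methoxy-2-methyl-1-benzofuran-3(2H)-one (racemic) | CC1Oc2cc(OC)ccc2C1=O | intermediate
5 | [(6-methoxy-2-methyl-1-benzofuran-3-yl)oxy]trimethylsilane | Cc1oc2cc(OC)ccc2c1O[Si](C)(C)C | intermediate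
6 | formaldehyde | C=O | starting material
7 | (2S)-2-(hydroxymethyl)-6-methoxy-2-methyl-1-benzofuran-3(2H)-one | OC[C@@]1(C)C(=O)c2ccc(OC)cc2O1 | intermediate
8 | (2S)-2-({[tert-butyl(dimethyl)silyl]oxy}methyl)-6-methoxy-2-methyl-1-benzofuran-3(2H)-one | CC(C)(C)[Si](C)(C)OC[C@@]1(C)C(=O)c2ccc(OC)cc2O1 | intermediate
9 | (trimethylsilyl)diazomethane | C[Si](C)(C)C=[N+]=[N-] | starting material
10 | (2S)-2-({[tert-butyl(dimethyl)silyl]oxy}methyl)-7-methoxy-2-methyl-4-(trimethylsilyl)-2H-chromen-3(4H)-one (C4 epimers) | CC(C)(C)[Si](C)(C)OC[C@@]1(C)C(=O)C([Si](C)(C)C)c2ccc(OC)cc2O1 | intermediate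
11 | (2S)-2-({[tert-butyl(dimethyl)silyl]oxy}methyl)-7-methoxy-2-methyl-2H-chromen-3(4H)-one | CC(C)(C)[Si](C)(C)OC[C@@]1(C)C(=O)Cc2ccc(OC)cc2O1 | intermediate
12 | (2S)-2-({[tert-butyl(dimethyl)silyl]oxy}methyl)-7-methoxy-2-methyl-3,4-dihydro-2H-chromen-3-ol (C3 epimers) | CC(C)(C)[Si](C)(C)OC[C@@]1(C)C(O)Cc2ccc(OC)cc2O1 | intermediate
13 | (2S)-6-bromo-2-({[tert-butyl(dimethyl)silyl]oxy}methyl)-7-methoxy-2-methyl-3,4-dihydro-2H-chromen-3-ol (C3 epimers) | CC(C)(C)[Si](C)(C)OC[C@@]1(C)C(O)Cc2cc(Br)c(OC)cc2O1 | intermediate
14 | (2S)-6-bromo-2-({[tert-butyl(dimethyl)silyl]oxy}methyl)-7-methoxy-2-methyl-3,4-dihydro-2H-chromen-3-yl methanesulfonate (C3 epimers) | CC(C)(C)[Si](C)(C)OC[C@@]1(C)C(OS(C)(=O)=O)Cc2cc(Br)c(OC)cc2O1 | intermediate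
15 | {[(2R)-6-bromo-7-methoxy-2-methyl-2H-chromen-2-yl]methoxy}(tert-butyl)dimethylsilane | CC(C)(C)[Si](C)(C)OC[C@@]1(C)C=Cc2cc(Br)c(OC)cc2O1 | intermediate
16 | [(2R)-2-({[tert-butyl(dimethyl)silyl]oxy}methyl)-7-methoxy-2-methyl-2H-chromen-6-yl]lithium | CC(C)(C)[Si](C)(C)OC[C@@]1(C)C=Cc2cc([Li])c(OC)cc2O1 | intermediate
17 | 1-[(2R)-2-({[tert-butyl(dimethyl)silyl]oxy}methyl)-7-methoxy-2-methyl-2H-chromen-6-yl]ethan-1-one | CC(C)(C)[Si](C)(C)OC[C@@]1(C)C=Cc2cc(C(C)=O)c(OC)cc2O1 | intermediate
18 | 1-[(2R)-2-({[tert-butyl(dimethyl)silyl]oxy}methyl)-7-hydroxy-2-methyl-2H-chromen-6-yl]ethan-1-one | CC(C)(C)[Si](C)(C)OC[C@@]1(C)C=Cc2cc(C(C)=O)c(O)cc2O1 | intermediate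
19 | 1-[(2R)-7-hydroxy-2-(hydroxymethyl)-2-methyl-2H-chromen-6-yl]ethan-1-one | OC[C@@]1(C)C=Cc2cc(C(C)=O)c(O)cc2O1 | intermediate
20 | ferulic acid, (E)-3-(4-hydroxy-3-methoxyphenyl)prop-2-enoic acid | COc1cc(/C=C/C(=O)O)ccc1O | starting material
21 | (E)-3-[4-(acetyloxy)-3-methoxyphenyl]prop-2-enoic acid | COc1cc(/C=C/C(=O)O)ccc1OC(C)=O | intermediate
22 | (E)-3-[4-(acetyloxy)-3-methoxyphenyl]prop-2-enoyl chloride | COc1cc(/C=C/C(Cl)=O)ccc1OC(C)=O | intermediate
23 | [(2R)-6-acetyl-7-hydroxy-2-methyl-2H-chromen-2-yl]methyl (E)-3-[4-(acetyloxy)-3-methoxyphenyl]prop-2-enoate | COc1cc(/C=C/C(=O)OC[C@@]2(C)C=Cc3cc(C(C)=O)c(O)cc3O2)ccc1OC(C)=O | intermediate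
24 | [(2R)-6-acetyl-7-hydroxy-2-methyl-2H-chromen-2-yl]methyl (E)-3-(4-hydroxy-3-methoxyphenyl)prop-2-enoate | COc1cc(/C=C/C(=O)OC[C@@]2(C)C=Cc3cc(C(C)=O)c(O)cc3O2)ccc1O | target

## Step count and least certain steps

Total: 15 steps. Longest linear sequence: 14 steps (steps 1 to 12, 14 and 15, from 1); step 13 is a one-step side branch.

**Step 6 (key step).**
- Most likely failure: no addition of the diazo carbon, because the C3 carbonyl of 8 is next to a quaternary carbon and is deactivated by the para-methoxy group and the ring oxygen. The β-oxido diazonium could also close to a spiro-epoxide instead of rearranging.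
- Fallback, from 8 to 11: Wittig methylenation of 8 (Ph3PCH3Br, KOtBu, toluene, reflux; the ketone cannot enolise) should give tert-butyl{[(2R)-6-methoxy-2-methyl-3-methylidene-2,3-dihydro-1-benzofuran-2-yl]methoxy}dimethylsilane F1. Oxidative rearrangement of this exocyclic styrene with the hypervalent iodine reagent PhI(OH)OTs in 95% MeOH at 0 °C then moves the aryl group onto the former methylidene carbon and should give 11. This ring expansion is known for 1-methylidene benzocycloalkanes. It is quenched with bicarbonate as soon as F1 is consumed, to spare the silyl ether.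

**Step 4.**
- Most likely failure: hydrolysis of the enol silane in the aqueous medium before C–C bond formation. Facial selectivity may also be lower than with carbocyclic analogues, because the ring oxygen makes the two flanks of the enol silane more alike.
- Fallback, from 4 to 7: base-catalysed hydroxymethylation of 4 (aqueous 6, catalytic Et3N, THF) should give racemic 2-(hydroxymethyl)-6-methoxy-2-methyl-1-benzofuran-3(2H)-one F2. Kinetic resolution by lipase-catalysed acetylation with vinyl acetate then separates unreacted (S)-7 from [(2R)-6-methoxy-2-methyl-3-oxo-2,3-dihydro-1-benzofuran-2-yl]methyl acetate F3. This is written for an enzyme that acylates the R alcohol; which antipode reacts must be established.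

**Step 9.**
- Most likely failure: slow anti-elimination from the C3 epimer that cannot place the mesylate and a C4–H antiperiplanar without strain. Ionisation at C3 with participation of O1 and ring contraction could also compete.
- Fallback, from 13 to 15: dehydration with the Burgess reagent (toluene, 70 °C) passes through methyl N-({[(2S)-6-bromo-2-({[tert-butyl(dimethyl)silyl]oxy}methyl)-7-methoxy-2-methyl-3,4-dihydro-2H-chromen-3-yl]oxy}sulfonyl)carbamate F4, not isolated, which loses a syn C4–H in an intramolecular elimination and should give 15 without external base.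

**Step 11.**
- Most likely failure: ionisation of the allylic C2–O1 bond or addition of HCl across C3=C4 while the Lewis acid is present.
- Fallback, from 13 to 18: the methyl group is removed while C3–C4 is still saturated.
  - Bromine–lithium exchange on 13 (n-BuLi, 2.2 equiv) and acylation with N-methoxy-N-methylacetamide should give 1-[(2S)-2-({[tert-butyl(dimethyl)silyl]oxy}methyl)-3-hydroxy-7-methoxy-2-methyl-3,4-dihydro-2H-chromen-6-yl]ethan-1-one F5.
  - Mesylation gives (2S)-6-acetyl-2-({[tert-butyl(dimethyl)silyl]oxy}methyl)-7-methoxy-2-methyl-3,4-dihydro-2H-chromen-3-yl methanesulfonate F6.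
  - BCl3 at −78 °C gives (2S)-6-acetyl-2-({[tert-butyl(dimethyl)silyl]oxy}methyl)-7-hydroxy-2-methyl-3,4-dihydro-2H-chromen-3-yl methanesulfonate F7.
  - DBU in toluene then eliminates to 18.

## Further compounds

F1 | step 6 | tert-butyl{[(2R)-6-methoxy-2-methyl-3-methylidene-2,3-dihydro-1-benzofuran-2-yl]methoxy}dimethylsilane | CC(C)(C)[Si](C)(C)OC[C@@]1(C)C(=C)c2ccc(OC)cc2O1
F2 | step 4 | 2-(hydroxymethyl)-6-methoxy-2-methyl-1-benzofuran-3(2H)-one (racemic) | OCC1(C)C(=O)c2ccc(OC)cc2O1
F3 | step 4 | [(2R)-6-methoxy-2-methyl-3-oxo-2,3-dihydro-1-benzofuran-2-yl]methyl acetate | CC(=O)OC[C@]1(C)C(=O)c2ccc(OC)cc2O1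
F4 | step 9 | methyl N-({[(2S)-6-bromo-2-({[tert-butyl(dimethyl)silyl]oxy}methyl)-7-methoxy-2-methyl-3,4-dihydro-2H-chromen-3-yl]oxy}sulfonyl)carbamate (C3 epimers) | CC(C)(C)[Si](C)(C)OC[C@@]1(C)C(OS(=O)(=O)NC(=O)OC)Cc2cc(Br)c(OC)cc2O1
F5 | step 11 | 1-[(2S)-2-({[tert-butyl(dimethyl)silyl]oxy}methyl)-3-hydroxy-7-methoxy-2-methyl-3,4-dihydro-2H-chromen-6-yl]ethan-1-one (C3 epimers) | CC(C)(C)[Si](C)(C)OC[C@@]1(C)C(O)Cc2cc(C(C)=O)c(OC)cc2O1
F6 | step 11 | (2S)-6-acetyl-2-({[tert-butyl(dimethyl)silyl]oxy}methyl)-7-methoxy-2-methyl-3,4-dihydro-2H-chromen-3-yl methanesulfonate (C3 epimers) | CC(C)(C)[Si](C)(C)OC[C@@]1(C)C(OS(C)(=O)=O)Cc2cc(C(C)=O)c(OC)cc2O1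
F7 | step 11 | (2S)-6-acetyl-2-({[tert-butyl(dimethyl)silyl]oxy}methyl)-7-hydroxy-2-methyl-3,4-dihydro-2H-chromen-3-yl methanesulfonate (C3 epimers) | CC(C)(C)[Si](C)(C)OC[C@@]1(C)C(OS(C)(=O)=O)Cc2cc(C(C)=O)c(O)cc2O1
A1 | alternative 1 | 4,6-diacetylresorcinol | CC(=O)c1cc(C(C)=O)c(O)cc1O
A2 | alternative 1 | 1-{[tert-butyl(dimethyl)silyl]oxy}propan-2-one | CC(=O)CO[Si](C)(C)C(C)(C)C
A3 | alternative 1 | (2R)-6-acetyl-2-({[tert-butyl(dimethyl)silyl]oxy}methyl)-7-hydroxy-2-methyl-2,3-dihydro-4H-chromen-4-one | CC(C)(C)[Si](C)(C)OC[C@@]2(C)CC(=O)c3cc(C(C)=O)c(O)cc3O2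
A4 | alternative 2 | 1-[5-bromo-4-fluoro-2-(methoxymethoxy)phenyl]ethan-1-one | CC(=O)c1cc(Br)c(F)cc1OCOC
A5 | alternative 2 | (5R)-5-({[tert-butyl(dimethyl)silyl]oxy}methyl)-5-methyl-1,2-oxaborol-2(5H)-ol | CC(C)(C)[Si](C)(C)OC[C@@]1(C)C=CB(O)O1
A6 | alternative 2 | 1-[(2R)-2-({[tert-butyl(dimethyl)silyl]oxy}methyl)-7-(methoxymethoxy)-2-methyl-2H-chromen-6-yl]ethan-1-one | CC(C)(C)[Si](C)(C)OC[C@@]2(C)C=Cc3cc(C(C)=O)c(OCOC)cc3O2
A7 | alternative 3 | 5-acetyl-2,4-dihydroxybenzaldehyde | CC(=O)c1cc(C=O)c(O)cc1O
A8 | alternative 3 | (E)-4-{[tert-butyl(dimethyl)silyl]oxy}-3-methylbut-2-enal | C/C(CO[Si](C)(C)C(C)(C)C)=C\C=O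
A9 | alternative 3 | (2R)-6-acetyl-2-({[tert-butyl(dimethyl)silyl]oxy}methyl)-7-hydroxy-2-methyl-2H-chromene-3-carbaldehyde | CC(C)(C)[Si](C)(C)OC[C@@]2(C)C(C=O)=Cc3cc(C(C)=O)c(O)cc3O2
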